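The dibenzoylmethane is cut between C1 of ring A (the 4-hydroxy-2-methoxy-3-prenylphenyl ring) and the ketone carbon it carries. The rest of the propane-1,3-dione, its acidic CH2 and the ring-B ketone, is hidden as an alkyne. The three-carbon bridge therefore arrives on ring B as an arylpropiolic Weinreb amide without acidic hydrogen. The key step adds the ring-A aryllithium, held by the neighbouring C2 methoxy oxygen, to this amide and should give the complete C26 skeleton as an ynone in one operation. The ynone polarity then dictates that water enters only at the alkyne carbon bound to ring B. The precursors are a bromoarene and an alkynyl Weinreb amide, both MOM-protected.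

Key step: step 6

Assumption: N-methoxy-N-methylprop-2-ynamide (9) is taken as a catalogue compound (otherwise one amide coupling from propiolic acid), and the 1,3-dione is written throughout as its diketo tautomer.

Step 1
Reactants: 1 4-bromo-3-methoxyphenol
Product: 2 1-bromo-2-methoxy-4-(methoxymethoxy)benzene
Conditions: NaH, MOMCl, DMF, 0 °C to rt
Reagents that add atoms: chloromethyl methyl ether (MOMCl), COCCl
Why: Williamson-type O-alkylation of the sodium phenoxide installs an acetal that protects the later 4-OH of ring A and serves as second directing group in step 2.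

Step 2
Reactants: 2 1-bromo-2-methoxy-4-(methoxymethoxy)benzene; 3 prenyl bromide (1-bromo-3-methylbut-2-ene)
Product: 5 1-bromo-2-methoxy-4-(methoxymethoxy)-3-(3-methylbut-2-en-1-yl)benzene, via lithiated bromoarene 4 (not isolated)
Conditions: LiTMP (TMPH + n-BuLi), THF, −78 °C; then 3, CuBr·SMe2 (10 mol %), −78 to 0 °C
Reagents that add atoms: none
Why: Directed ortho-metalation, in which the hydrogen between the OMe and OMOM oxygens is the most acidic ring hydrogen and both oxygens bind lithium, the amide base cannot undergo bromine–lithium exchange, and the aryllithium is alkylated at the unhindered CH2 terminus of prenyl bromide (SN2).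

Step 3
Reactants: 6 4-iodophenol; 3 prenyl bromide
Product: 7 4-iodo-2-(3-methylbut-2-en-1-yl)phenol
Conditions: NaH, toluene, 0 °C to rt; then 3, rt to 40 °C
Reagents that add atoms: none
Why: ortho-C-alkylation of a tight sodium phenoxide ion pair in a non-polar solvent, with the para position blocked by iodine and the two ortho positions equivalent, so only one C-prenyl isomer can arise.

Step 4
Reactants: 7 4-iodo-2-(3-methylbut-2-en-1-yl)phenol
Product: 8 4-iodo-1-(methoxymethoxy)-2-(3-methylbut-2-en-1-yl)benzene
Conditions: NaH, MOMCl, DMF, 0 °C to rt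
Reagents that add atoms: chloromethyl methyl ether (MOMCl), COCCl
Why: Williamson-type O-alkylation removes the acidic OH before the organolithium step and uses the same protecting group as ring A, so that one final operation frees both phenols.

Step 5
Reactants: 8 4-iodo-1-(methoxymethoxy)-2-(3-methylbut-2-en-1-yl)benzene; 9 N-methoxy-N-methylprop-2-ynamide
Product: 10 N-methoxy-3-[4-(methoxymethoxy)-3-(3-methylbut-2-en-1-yl)phenyl]-N-methylprop-2-ynamide
Conditions: PdCl2(PPh3)2 (3 mol %), CuI (5 mol %), Et3N, THF, degassed, rt
Reagents that add atoms: none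
Why: Sonogashira coupling of an aryl iodide with a terminal propiolamide proceeds at room temperature, where the tertiary amine base cannot add irreversibly to the acceptor alkyne and the prenyl group and MOM ether are inert.

Step 6
Reactants: 5 1-bromo-2-methoxy-4-(methoxymethoxy)-3-(3-methylbut-2-en-1-yl)benzene; 10 N-methoxy-3-[4-(methoxymethoxy)-3-(3-methylbut-2-en-1-yl)phenyl]-N-methylprop-2-ynamide
Product: 13 1-[2-methoxy-4-(methoxymethoxy)-3-(3-methylbut-2-en-1-yl)phenyl]-3-[4-(methoxymethoxy)-3-(3-methylbut-2-en-1-yl)phenyl]prop-2-yn-1-one, via ring-A aryllithium 11 (not isolated), via tetrahedral lithium chelate 12 (not isolated)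
Conditions: 5, n-BuLi, THF, −78 °C; then 10 in THF, −78 to −30 °C; transfer into cold 0.5 M aq. HCl/Et2O
Reagents that add atoms: none
Why: Bromine–lithium exchange on 5, far faster at −78 °C than deprotonation of the allylic–benzylic CH2 or lithiation next to OMOM, puts lithium exactly on C1 of ring A, where the C2 methoxy oxygen coordinates it. The aryllithium adds 1,2 to the amide carbonyl of 10, and the N-methoxy oxygen locks adduct 12 as a five-membered lithium chelate, so no second addition can occur and the ketone appears only on the acidic quench. The closest known reaction type is the Weinreb ketone synthesis in its alkynyl-amide (ynone-forming) variant. No ring is closed and no stereocentre survives, because the carbinolamine carbon of 12 collapses to C=O. The step needs carbonyl attack to win over conjugate addition and over proton transfer: the hard, chelating organolithium favours the carbonyl, the electron-rich 4-alkoxyaryl group weakens the alkyne as an acceptor, and masking C2 and C3 of the dione as C≡C removes the strongly acidic CH2 that would quench any aryl metal. Any conjugate adduct of liberated MeNHOMe with 13 is harmless, since step 7 hydrolyses it to the same dione.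

Step 7
Reactants: 13 1-[2-methoxy-4-(methoxymethoxy)-3-(3-methylbut-2-en-1-yl)phenyl]-3-[4-(methoxymethoxy)-3-(3-methylbut-2-en-1-yl)phenyl]prop-2-yn-1-one
Product: 15 1-[4-hydroxy-2-methoxy-3-(3-methylbut-2-en-1-yl)phenyl]-3-[4-hydroxy-3-(3-methylbut-2-en-1-yl)phenyl]propane-1,3-dione (target), via pyrrolidine enaminone 14 (not isolated)
Conditions: pyrrolidine, THF, rt; then 3 M aq. HCl, THF, 45 °C
Reagents that add atoms: water, O; pyrrolidine, C1CCNC1 (present only in intermediate 14, released again)
Why: Conjugate (aza-Michael) addition of pyrrolidine fixes the heteroatom on the alkyne carbon bound to ring B, and aqueous acid then hydrolyses the vinylogous amide to the 1,3-dione and cleaves both MOM acetals in the same flask (enaminone hydrolysis and acetal hydrolysis).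

Compound list
1 | 4-bromo-3-methoxyphenol | COc1cc(O)ccc1Br | starting material
2 | 1-bromo-2-methoxy-4-(methoxymethoxy)benzene | COCOc1ccc(Br)c(OC)c1 | intermediate
3 | prenyl bromide (1-bromo-3-methylbut-2-ene) | CC(C)=CCBr | starting material
4 | [3-bromo-2-methoxy-6-(methoxymethoxy)phenyl]lithium (lithium between OMe and OMOM) | COCOc1ccc(Br)c(OC)c1[Li] | intermediate
5 | 1-bromo-2-methoxy-4-(methoxymethoxy)-3-(3-methylbut-2-en-1-yl)benzene (ring-A bromide) | COCOc1ccc(Br)c(OC)c1CC=C(C)C | intermediate
6 | 4-iodophenol | Oc1ccc(I)cc1 | starting material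
7 | 4-iodo-2-(3-methylbut-2-en-1-yl)phenol | CC(C)=CCc1cc(I)ccc1O | intermediate
8 | 4-iodo-1-(methoxymethoxy)-2-(3-methylbut-2-en-1-yl)benzene | COCOc1ccc(I)cc1CC=C(C)C | intermediate
9 | N-methoxy-N-methylprop-2-ynamide | C#CC(=O)N(C)OC | starting material
10 | N-methoxy-3-[4-(methoxymethoxy)-3-(3-methylbut-2-en-1-yl)phenyl]-N-methylprop-2-ynamide (ring-B alkynyl Weinreb amide) | COCOc1ccc(C#CC(=O)N(C)OC)cc1CC=C(C)C | intermediate
11 | [2-methoxy-4-(methoxymethoxy)-3-(3-methylbut-2-en-1-yl)phenyl]lithium | COCOc1ccc([Li])c(OC)c1CC=C(C)C | intermediate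
12 | lithium alkoxide of the tetrahedral adduct of 11 and 10 (racemic, N-OMe chelated) | COCOc1ccc(C(O[Li])(C#Cc2ccc(OCOC)c(CC=C(C)C)c2)N(C)OC)c(OC)c1CC=C(C)C | intermediate
13 | 1-[2-methoxy-4-(methoxymethoxy)-3-(3-methylbut-2-en-1-yl)phenyl]-3-[4-(methoxymethoxy)-3-(3-methylbut-2-en-1-yl)phenyl]prop-2-yn-1-one (ynone) | COCOc1ccc(C(=O)C#Cc2ccc(OCOC)c(CC=C(C)C)c2)c(OC)c1CC=C(C)C | intermediate
14 | (E)-3-(pyrrolidin-1-yl) enone from 13, nitrogen on the carbon bound to ring B (drawn E, geometry without consequence) | COCOc1ccc(C(=O)/C=C(/N2CCCC2)c2ccc(OCOC)c(CC=C(C)C)c2)c(OC)c1CC=C(C)C | intermediate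
15 | 1-[4-hydroxy-2-methoxy-3-(3-methylbut-2-en-1-yl)phenyl]-3-[4-hydroxy-3-(3-methylbut-2-en-1-yl)phenyl]propane-1,3-dione | COc1c(C(=O)CC(=O)c2ccc(O)c(CC=C(C)C)c2)ccc(O)c1CC=C(C)C | target

Total step count: 7.
Longest linear sequence: 5 (steps 3, 4, 5, 6, 7).

Steps most likely to fail

Step 2. The deprotonation may stay incomplete. It may also occur in part at the hydrogen next to bromine, followed by loss of lithium bromide to an aryne. The fallback sets out from 1 and comes back at 5, and it exchanges the directing group for the strongest oxygen-based one so that plain LDA suffices.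
- Phenol 1 is carbamoylated (ClCONEt2, NaH, THF) to 4-bromo-3-methoxyphenyl diethylcarbamate F1.
- LDA in THF at −78 °C lithiates between carbamate and methoxy to the lithiated carbamate F2.
- F2 is alkylated with 3 at low temperature, before an anionic Fries shift can start, to 4-bromo-3-methoxy-2-(3-methylbut-2-en-1-yl)phenyl diethylcarbamate F3.
- KOH in refluxing ethanol frees 4-bromo-3-methoxy-2-(3-methylbut-2-en-1-yl)phenol F4.
- NaH/MOMCl converts F4 into 5.

Step 3. O-alkylation and a second alkylation may outrun the ortho-C-alkylation of the phenoxide. The fallback sets out from 6 and comes back at 7, accepting the O-alkylation and moving the group afterwards.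
- Compound 6 is O-prenylated with 3 (K2CO3, acetone, reflux) to 1-iodo-4-[(3-methylbut-2-en-1-yl)oxy]benzene F5.
- The prenyl group is then shifted to the ortho carbon by an acid-clay-catalysed [1,3] rearrangement (montmorillonite K10, CH2Cl2, 0 °C to rt), giving 7.

Step 7. Acid-catalysed addition of a freed phenolic OH to its neighbouring prenyl double bond (closure to a dimethylchroman) may compete with the slower acetal cleavage. The fallback sets out from 13 and comes back at 15. It separates the two events and never exposes the free ortho-prenylphenols to a Brønsted acid.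
- Compound 13 is taken to 14 with pyrrolidine as before.
- Compound 14 is hydrolysed with aqueous oxalic acid in THF at rt, which leaves the MOM ethers intact. This gives 1-[2-methoxy-4-(methoxymethoxy)-3-(3-methylbut-2-en-1-yl)phenyl]-3-[4-(methoxymethoxy)-3-(3-methylbut-2-en-1-yl)phenyl]propane-1,3-dione F6.
- Both acetals of F6 are then transferred to a thiol under Lewis acid activation (ZnBr2, n-PrSH, CH2Cl2, 0 °C, short contact) to give 15.

Further compounds
F1 | step 2 | 4-bromo-3-methoxyphenyl diethylcarbamate | CCN(CC)C(=O)Oc1ccc(Br)c(OC)c1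
F2 | step 2 | 4-bromo-2-lithio-3-methoxyphenyl diethylcarbamate | CCN(CC)C(=O)Oc1ccc(Br)c(OC)c1[Li]
F3 | step 2 | 4-bromo-3-methoxy-2-(3-methylbut-2-en-1-yl)phenyl diethylcarbamate | CCN(CC)C(=O)Oc1ccc(Br)c(OC)c1CC=C(C)C
F4 | step 2 | 4-bromo-3-methoxy-2-(3-methylbut-2-en-1-yl)phenol | COc1c(Br)ccc(O)c1CC=C(C)C
F5 | step 3 | 1-iodo-4-[(3-methylbut-2-en-1-yl)oxy]benzene | CC(C)=CCOc1ccc(I)cc1
F6 | step 7 | 1-[2-methoxy-4-(methoxymethoxy)-3-(3-methylbut-2-en-1-yl)phenyl]-3-[4-(methoxymethoxy)-3-(3-methylbut-2-en-1-yl)phenyl]propane-1,3-dione | COCOc1ccc(C(=O)CC(=O)c2ccc(OCOC)c(CC=C(C)C)c2)c(OC)c1CC=C(C)C
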